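1. Feature used: on the cyclopentenone ring (C8–C12) the tertiary C12–O bond and the C8–C7 bond lie on the same face, so O–C12–C8–C7–C6 can be closed as a γ-lactone cis-fused to the carbocycle (a 2-oxabicyclo[3.3.0]octane) that stores both the C12 oxygen and a C6 aldehyde.
2. Late disconnections: C9 ketone from its silyl-protected carbinol (last step); C4 and C12 acetates from the diol; the (4S)-carbinol from CBS reduction of a C4 enone; the (E)-C5=C6 bond from a Wittig reaction of the C6 lactol with a keto ylide carrying C1–C5; the (14Z)-alkene from the alkyne.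
3. C9 oxygen: allylic oxidation of the C10=C11 alkene lactone, which comes from dehydroiodination of the iodolactone.
4. Key disconnection: the C12–O bond by iodolactonisation of acid 12; its C8 centre is set by Johnson–Claisen chirality transfer from (R)-allylic alcohol 7, made by CBS reduction of enone 6 from cyclopentane-1,3-dione and 1-bromooct-2-yne.
5. Ring order: the carbocycle is present from compound 1; the lactone ring is closed in step 7 and opened again in step 15.

Key step: step 7

Remark: atom labels C1–C20 follow prostanoid numbering (C1 ester carbon, C8–C12 ring, C13–C20 eight-carbon chain); assumption: the C9 carbinol in 16–19 and 23–26 is drawn as the epimer expected from hydride delivery to the convex face, and its configuration is of no consequence because C9 is oxidised to the ketone in the last step.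

Step 1
Reactants: 1 cyclopentane-1,3-dione; 2 1-bromooct-2-yne
Product: 3 2-(oct-2-yn-1-yl)cyclopentane-1,3-dione
Conditions: KOH (1.0 equiv), H2O/1,4-dioxane, 60 °C
Reagents that add atoms: none
Why: C-alkylation of the stabilised 1,3-dione enolate by SN2 displacement at the primary propargylic bromide, in a protic medium where hydrogen bonding to the enolate oxygens favours reaction through carbon.

Step 2
Reactants: 3 2-(oct-2-yn-1-yl)cyclopentane-1,3-dione
Product: 4 3-(2-methylpropoxy)-2-(oct-2-yn-1-yl)cyclopent-2-en-1-one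
Conditions: iBuOH, TsOH·H2O (cat.), toluene, reflux, Dean–Stark
Reagents that add atoms: 2-methylpropan-1-ol, CC(C)CO
Why: Acid-catalysed enol etherification (vinylogous ester formation) driven by azeotropic removal of water; the dione is symmetrical, so only one enol ether can form.

Step 3
Reactants: 4 3-(2-methylpropoxy)-2-(oct-2-yn-1-yl)cyclopent-2-en-1-one
Product: 6 2-(oct-2-yn-1-yl)cyclopent-2-en-1-one, via allylic alcohol 5 (not isolated)
Conditions: LiAlH4, Et2O, 0 °C; then 2 M HCl, THF, rt
Reagents that add atoms: water, O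
Why: Stork–Danheiser-type reduction and hydrolytic transposition: 1,2-reduction of the vinylogous ester carbonyl, then acid-promoted loss of water and hydrolysis of the enol ether, relocates the carbonyl and gives the 2-alkyl enone, the isolated alkyne being inert to LiAlH4 at 0 °C.

Step 4
Reactants: 6 2-(oct-2-yn-1-yl)cyclopent-2-en-1-one
Product: 7 (1R)-2-(oct-2-yn-1-yl)cyclopent-2-en-1-ol
Conditions: (S)-2-methyl-CBS-oxazaborolidine (0.2 equiv), catecholborane (1.8 equiv), toluene, −78 °C; MeOH quench
Reagents that add atoms: none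
Why: Corey–Bakshi–Shibata reduction, in which the ketone binds the oxazaborolidine boron anti to the bulkier substituted-alkenyl flank and hydride is delivered intramolecularly to give the (R)-carbinol at C11, while catecholborane at −78 °C leaves alkyne and alkene untouched.

Step 5
Reactants: 7 (1R)-2-(oct-2-yn-1-yl)cyclopent-2-en-1-ol; 8 triethyl orthoacetate
Product: 11 ethyl 2-[(1R)-2-(oct-2-yn-1-yl)cyclopent-2-en-1-yl]acetate, via mixed orthoester 9 (not isolated), via ketene acetal 10 (not isolated)
Conditions: 8 (6 equiv), EtCO2H (cat.), 140 °C, EtOH distilled off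
Reagents that add atoms: none
Why: Johnson–Claisen rearrangement, whose [3,3]-sigmatropic shift within the five-membered ring is necessarily suprafacial, so the C11–O configuration is transferred to the new C8–C7 bond on the same face [(R) at C8] while the alkene moves to C11=C12.

Step 6
Reactants: 11 ethyl 2-[(1R)-2-(oct-2-yn-1-yl)cyclopent-2-en-1-yl]acetate
Product: 12 2-[(1R)-2-(oct-2-yn-1-yl)cyclopent-2-en-1-yl]acetic acid
Conditions: LiOH·H2O, THF/MeOH/H2O, rt; then 1 M HCl
Reagents that add atoms: lithium hydroxide, [Li+].[OH-]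
Why: Saponification by acyl substitution with hydroxide; the C8 stereocentre is β to the carbonyl and cannot epimerise.

Step 7
Reactants: 12 2-[(1R)-2-(oct-2-yn-1-yl)cyclopent-2-en-1-yl]acetic acid
Product: 13 (3aR,6S,6aS)-6-iodo-6a-(oct-2-yn-1-yl)hexahydro-2H-cyclopenta[b]furan-2-one
Conditions: I2 (1.5 equiv), NaHCO3 (3 equiv), THF/H2O, 0 °C, dark
Reagents that add atoms: iodine, II
Why: Iodine adds reversibly to the electron-rich trisubstituted C11=C12 ring alkene as a bridged iodonium ion, and only the ion on the face opposite the C8 acetate arm can be opened by the carboxylate, which attacks anti at the tertiary carbon C12, forming the C12–O bond and leaving the C11–I bond trans to it. The closest known reaction type is the kinetic iodolactonisation of γ,δ-unsaturated acids with I2 and aqueous NaHCO3 to cis-fused iodo-γ-lactones, as with cyclopent-2-enylacetic acids. The γ-lactone ring (O, C12, C8, C7, C6) closes in the 5-exo-trig mode, the 6-endo alternative requiring attack at the less substituted C11 and a bridged δ-lactone. The C12 configuration is dictated by the C8 stereocentre, because the two-carbon tether can deliver oxygen only to its own face (cis ring fusion, oxygen cis to C7), and the C11 configuration follows from anti addition. The step needs chemoselectivity for the ring alkene over the C14≡C15 alkyne, which should follow from the much lower reactivity of an unactivated internal alkyne towards I2 at 0 °C and from the absence of a carboxylate within reach of it.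

Step 8
Reactants: 13 (3aR,6S,6aS)-6-iodo-6a-(oct-2-yn-1-yl)hexahydro-2H-cyclopenta[b]furan-2-one
Product: 14 (3aR,6aS)-6a-(oct-2-yn-1-yl)-3,3a,4,6a-tetrahydro-2H-cyclopenta[b]furan-2-one
Conditions: DBU (3 equiv), toluene, 80 °C
Reagents that add atoms: none
Why: E2 dehydroiodination in which, C12 being quaternary, the only β-hydrogens are on C10 and the one anti-periplanar to iodine is removed by the amidine base, giving the C10=C11 alkene without touching the lactone.

Step 9
Reactants: 14 (3aR,6aS)-6a-(oct-2-yn-1-yl)-3,3a,4,6a-tetrahydro-2H-cyclopenta[b]furan-2-one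
Product: 15 (3aR,6aR)-6a-(oct-2-yn-1-yl)-3,3a-dihydro-2H-cyclopenta[b]furan-2,4(6aH)-dione
Conditions: Rh2(cap)4 [dirhodium tetrakis(caprolactamate)] (1 mol %), tBuOOH (70% aq., 5 equiv), CH2Cl2, rt
Reagents that add atoms: tert-butyl hydroperoxide, CC(C)(C)OO
Why: Allylic C–H oxidation by the dirhodium caprolactamate/tBuOOH system, in which the tert-butylperoxyl radical abstracts the weakest C–H (the ring allylic C9–H, the only allylic hydrogens of this alkene and weaker than the propargylic ones), the allyl radical is captured at the less hindered C9 terminus remote from the quaternary C12, and the mixed peroxide collapses to the enone under base-free conditions that spare the 4-acyloxy enone.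

Step 10
Reactants: 15 (3aR,6aR)-6a-(oct-2-yn-1-yl)-3,3a-dihydro-2H-cyclopenta[b]furan-2,4(6aH)-dione
Product: 16 (3aS,4S,6aR)-4-hydroxy-6a-(oct-2-yn-1-yl)-3,3a,4,6a-tetrahydro-2H-cyclopenta[b]furan-2-one
Conditions: NaBH4, CeCl3·7H2O, MeOH, −78 °C
Reagents that add atoms: none
Why: Luche reduction, a CeCl3-mediated 1,2-reduction of the enone at low temperature with hydride expected on the convex face anti to the C8 arm, so that the C9 hydroxyl is cis to the lactone ring, the lactone itself not being reduced.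

Step 11
Reactants: 16 (3aS,4S,6aR)-4-hydroxy-6a-(oct-2-yn-1-yl)-3,3a,4,6a-tetrahydro-2H-cyclopenta[b]furan-2-one
Product: 17 (3aS,4S,6aR)-4-[(tert-butyldimethylsilyl)oxy]-6a-(oct-2-yn-1-yl)-3,3a,4,6a-tetrahydro-2H-cyclopenta[b]furan-2-one
Conditions: TBSOTf, 2,6-lutidine, CH2Cl2, −78 → 0 °C
Reagents that add atoms: tert-butyldimethylsilyl trifluoromethanesulfonate, CC(C)(C)[Si](C)(C)OS(=O)(=O)C(F)(F)F
Why: Silylation of the secondary allylic alcohol with a silyl triflate and a hindered pyridine base, fast at low temperature, so that the C9 hydroxyl is capped before it can attack the lactone carbonyl.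

Step 12
Reactants: 17 (3aS,4S,6aR)-4-[(tert-butyldimethylsilyl)oxy]-6a-(oct-2-yn-1-yl)-3,3a,4,6a-tetrahydro-2H-cyclopenta[b]furan-2-one
Product: 18 (3aS,4S,6aR)-4-[(tert-butyldimethylsilyl)oxy]-6a-[(2Z)-oct-2-en-1-yl]-3,3a,4,6a-tetrahydro-2H-cyclopenta[b]furan-2-one
Conditions: H2 (1 atm), Pd/CaCO3 poisoned with Pb(OAc)2 (Lindlar catalyst), quinoline, EtOAc, rt
Reagents that add atoms: none
Why: Lindlar semi-hydrogenation, in which syn delivery of H2 on lead-poisoned palladium stops at the (Z)-alkene and the ring alkene, flanked by the quaternary C12 and the silyloxy-bearing C9, is too hindered to be reduced.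

Step 13
Reactants: 18 (3aS,4S,6aR)-4-[(tert-butyldimethylsilyl)oxy]-6a-[(2Z)-oct-2-en-1-yl]-3,3a,4,6a-tetrahydro-2H-cyclopenta[b]furan-2-one
Product: 19 (3aS,4S,6aR)-4-[(tert-butyldimethylsilyl)oxy]-6a-[(2Z)-oct-2-en-1-yl]-3,3a,4,6a-tetrahydro-2H-cyclopenta[b]furan-2-ol (mixture of anomers)
Conditions: iBu2AlH (1.1 equiv), CH2Cl2, −78 °C
Reagents that add atoms: none
Why: Partial reduction of the γ-lactone with one equivalent of iBu2AlH at −78 °C, where the tetrahedral aluminium lactolate survives until work-up, gives the lactol as a latent C6 aldehyde.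

Step 14
Reactants: 20 methyl 5-bromo-4-oxopentanoate
Product: 22 methyl 4-oxo-5-(triphenylphosphoranylidene)pentanoate, via phosphonium bromide 21 (not isolated)
Conditions: PPh3, toluene, rt; then aq. NaOH, CH2Cl2, 0 °C
Reagents that add atoms: triphenylphosphine, c1ccc(cc1)P(c1ccccc1)c1ccccc1
Why: SN2 quaternisation of triphenylphosphine by the α-bromo ketone and deprotonation of the acidic phosphonium α-CH2 give the carbonyl-stabilised ylide that carries C1–C5.

Step 15
Reactants: 19 (3aS,4S,6aR)-4-[(tert-butyldimethylsilyl)oxy]-6a-[(2Z)-oct-2-en-1-yl]-3,3a,4,6a-tetrahydro-2H-cyclopenta[b]furan-2-ol; 22 methyl 4-oxo-5-(triphenylphosphoranylidene)pentanoate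
Product: 23 methyl (5E,8S,9S,12R,14Z)-9-[(tert-butyldimethylsilyl)oxy]-12-hydroxy-4-oxoprosta-5,10,14-trien-1-oate
Conditions: 22 (2.5 equiv), toluene, 90 °C
Reagents that add atoms: none
Why: Wittig olefination of the ring-opened hydroxy aldehyde form of the lactol with a keto-stabilised ylide, which gives the (E)-enone, and since no base is present the tertiary C12 hydroxyl is not expected to add back to the enone.

Step 16
Reactants: 23 methyl (5E,8S,9S,12R,14Z)-9-[(tert-butyldimethylsilyl)oxy]-12-hydroxy-4-oxoprosta-5,10,14-trien-1-oate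
Product: 24 methyl (4S,5E,8S,9S,12R,14Z)-9-[(tert-butyldimethylsilyl)oxy]-4,12-dihydroxyprosta-5,10,14-trien-1-oate
Conditions: (R)-2-methyl-CBS-oxazaborolidine (1.0 equiv), catecholborane (3 equiv), toluene, −78 °C; MeOH quench, pH 7 buffer
Reagents that add atoms: none
Why: Corey–Bakshi–Shibata reduction in which the (R)-catalyst binds the enone carbonyl anti to the alkenyl flank (the larger group) and delivers hydride 1,2 to give the (4S)-allylic alcohol; the crude γ-hydroxy ester is acetylated at once so that it cannot lactonise.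

Step 17
Reactants: 24 methyl (4S,5E,8S,9S,12R,14Z)-9-[(tert-butyldimethylsilyl)oxy]-4,12-dihydroxyprosta-5,10,14-trien-1-oate
Product: 25 methyl (4S,5E,8S,9S,12R,14Z)-4,12-diacetoxy-9-[(tert-butyldimethylsilyl)oxy]prosta-5,10,14-trien-1-oate
Conditions: Ac2O, Et3N, DMAP, CH2Cl2, rt
Reagents that add atoms: acetic anhydride, CC(=O)OC(C)=O
Why: DMAP-catalysed acylation through the N-acetylpyridinium ion esterifies the secondary C4 hydroxyl rapidly and the hindered tertiary allylic C12 hydroxyl on prolonged reaction, with no stereocentre affected and no enone yet present to suffer base-induced elimination.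

Step 18
Reactants: 25 methyl (4S,5E,8S,9S,12R,14Z)-4,12-diacetoxy-9-[(tert-butyldimethylsilyl)oxy]prosta-5,10,14-trien-1-oate
Product: 26 methyl (4S,5E,8S,9S,12R,14Z)-4,12-diacetoxy-9-hydroxyprosta-5,10,14-trien-1-oate
Conditions: HF·pyridine, pyridine, THF, 0 °C → rt
Reagents that add atoms: none
Why: Fluoride-mediated desilylation (Si–F bond formation) under buffered, weakly acidic conditions that leave both acetates and the methyl ester intact and do not promote acetyl migration to the C9 hydroxyl.

Step 19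
Reactants: 26 methyl (4S,5E,8S,9S,12R,14Z)-4,12-diacetoxy-9-hydroxyprosta-5,10,14-trien-1-oate
Product: 27 methyl (4S,5E,8R,12R,14Z)-4,12-diacetoxy-9-oxoprosta-5,10,14-trien-1-oate
Conditions: Dess–Martin periodinane, CH2Cl2, 0 °C → rt
Reagents that add atoms: none
Why: Dess–Martin oxidation of the secondary allylic alcohol to the enone under non-basic conditions, so that the 4-acetoxy enone does not eliminate acetic acid and C8, already trans to the octenyl chain, does not epimerise.

Compound list
1 | cyclopentane-1,3-dione | O=C1CCC(=O)C1 | starting material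
2 | 1-bromooct-2-yne | CCCCCC#CCBr | starting material
3 | 2-(oct-2-yn-1-yl)cyclopentane-1,3-dione | CCCCCC#CCC1C(=O)CCC1=O | intermediate
4 | 3-(2-methylpropoxy)-2-(oct-2-yn-1-yl)cyclopent-2-en-1-one | CCCCCC#CCC1=C(OCC(C)C)CCC1=O | intermediate
5 | 3-(2-methylpropoxy)-2-(oct-2-yn-1-yl)cyclopent-2-en-1-ol (racemic, not isolated) | CCCCCC#CCC1=C(OCC(C)C)CCC1O | intermediate
6 | 2-(oct-2-yn-1-yl)cyclopent-2-en-1-one | CCCCCC#CCC1=CCCC1=O | intermediate
7 | (1R)-2-(oct-2-yn-1-yl)cyclopent-2-en-1-ol | O[C@@H]1CCC=C1CC#CCCCCC | intermediate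
8 | triethyl orthoacetate | CCOC(C)(OCC)OCC | starting material
9 | mixed orthoester, 1,1-diethoxyethyl ether of 7 (not isolated) | CCOC(C)(OCC)O[C@@H]1CCC=C1CC#CCCCCC | intermediate
10 | ketene acetal, 1-ethoxyvinyl ether of 7 (not isolated) | C=C(OCC)O[C@@H]1CCC=C1CC#CCCCCC | intermediate
11 | ethyl 2-[(1R)-2-(oct-2-yn-1-yl)cyclopent-2-en-1-yl]acetate | CCCCCC#CCC1=CCC[C@@H]1CC(=O)OCC | intermediate
12 | 2-[(1R)-2-(oct-2-yn-1-yl)cyclopent-2-en-1-yl]acetic acid | CCCCCC#CCC1=CCC[C@@H]1CC(=O)O | intermediate
13 | (3aR,6S,6aS)-6-iodo-6a-(oct-2-yn-1-yl)hexahydro-2H-cyclopenta[b]furan-2-one (cis-fused, iodine trans to the lactone oxygen) | CCCCCC#CC[C@]12OC(=O)C[C@H]1CC[C@@H]2I | intermediate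
14 | (3aR,6aS)-6a-(oct-2-yn-1-yl)-3,3a,4,6a-tetrahydro-2H-cyclopenta[b]furan-2-one | CCCCCC#CC[C@]12OC(=O)C[C@H]1CC=C2 | intermediate
15 | (3aR,6aR)-6a-(oct-2-yn-1-yl)-3,3a-dihydro-2H-cyclopenta[b]furan-2,4(6aH)-dione | CCCCCC#CC[C@]12OC(=O)C[C@H]1C(=O)C=C2 | intermediate
16 | (3aS,4S,6aR)-4-hydroxy-6a-(oct-2-yn-1-yl)-3,3a,4,6a-tetrahydro-2H-cyclopenta[b]furan-2-one | CCCCCC#CC[C@]12OC(=O)C[C@H]1[C@@H](O)C=C2 | intermediate
17 | (3aS,4S,6aR)-4-[(tert-butyldimethylsilyl)oxy]-6a-(oct-2-yn-1-yl)-3,3a,4,6a-tetrahydro-2H-cyclopenta[b]furan-2-one | CCCCCC#CC[C@]12OC(=O)C[C@H]1[C@@H](O[Si](C)(C)C(C)(C)C)C=C2 | intermediate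
18 | (3aS,4S,6aR)-4-[(tert-butyldimethylsilyl)oxy]-6a-[(2Z)-oct-2-en-1-yl]-3,3a,4,6a-tetrahydro-2H-cyclopenta[b]furan-2-one | CCCCC/C=C\C[C@]12OC(=O)C[C@H]1[C@@H](O[Si](C)(C)C(C)(C)C)C=C2 | intermediate
19 | (3aS,4S,6aR)-4-[(tert-butyldimethylsilyl)oxy]-6a-[(2Z)-oct-2-en-1-yl]-3,3a,4,6a-tetrahydro-2H-cyclopenta[b]furan-2-ol (anomeric mixture) | CCCCC/C=C\C[C@]12OC(O)C[C@H]1[C@@H](O[Si](C)(C)C(C)(C)C)C=C2 | intermediate
20 | methyl 5-bromo-4-oxopentanoate | COC(=O)CCC(=O)CBr | starting material
21 | (5-methoxy-2,5-dioxopentyl)triphenylphosphonium bromide (not isolated) | COC(=O)CCC(=O)C[P+](c1ccccc1)(c1ccccc1)c1ccccc1.[Br-] | intermediate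
22 | methyl 4-oxo-5-(triphenylphosphoranylidene)pentanoate | COC(=O)CCC(=O)C=P(c1ccccc1)(c1ccccc1)c1ccccc1 | intermediate
23 | methyl (5E,8S,9S,12R,14Z)-9-[(tert-butyldimethylsilyl)oxy]-12-hydroxy-4-oxoprosta-5,10,14-trien-1-oate | CCCCC/C=C\C[C@@]1(O)C=C[C@H](O[Si](C)(C)C(C)(C)C)[C@@H]1C/C=C/C(=O)CCC(=O)OC | intermediate
24 | methyl (4S,5E,8S,9S,12R,14Z)-9-[(tert-butyldimethylsilyl)oxy]-4,12-dihydroxyprosta-5,10,14-trien-1-oate | CCCCC/C=C\C[C@@]1(O)C=C[C@H](O[Si](C)(C)C(C)(C)C)[C@@H]1C/C=C/[C@@H](O)CCC(=O)OC | intermediate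
25 | methyl (4S,5E,8S,9S,12R,14Z)-4,12-diacetoxy-9-[(tert-butyldimethylsilyl)oxy]prosta-5,10,14-trien-1-oate | CCCCC/C=C\C[C@@]1(OC(C)=O)C=C[C@H](O[Si](C)(C)C(C)(C)C)[C@@H]1C/C=C/[C@H](CCC(=O)OC)OC(C)=O | intermediate
26 | methyl (4S,5E,8S,9S,12R,14Z)-4,12-diacetoxy-9-hydroxyprosta-5,10,14-trien-1-oate | CCCCC/C=C\C[C@@]1(OC(C)=O)C=C[C@H](O)[C@@H]1C/C=C/[C@H](CCC(=O)OC)OC(C)=O | intermediate
27 | methyl (4S,5E,8R,12R,14Z)-4,12-diacetoxy-9-oxoprosta-5,10,14-trien-1-oate (CNP0171642.3) | CCCCC/C=C\C[C@@]1(OC(C)=O)C=CC(=O)[C@@H]1C/C=C/[C@H](CCC(=O)OC)OC(C)=O | target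

Total step count: 19
Longest linear sequence: 18 steps (steps 1–13 and 15–19, from 1 to 27); step 14 is a one-step side branch.

Steps most likely to fail

1. Step 9 (allylic oxidation). Hydrogen abstraction may also occur at the propargylic C16 methylene, the allyl radical may be oxygenated at C11 instead of C9, or the reaction may stall at the mixed peroxide. The fallback sets out from 14 and places the oxygen by substitution instead of radical recombination. Wohl–Ziegler bromination (N-bromosuccinimide, AIBN, PhCF3, 80 °C) should give the C9 allylic bromide F1, since the bromine atom is selective for the weakest C–H and allylic bromides settle at the less hindered C9 terminus. Silver-assisted hydrolysis (Ag2CO3, acetone/H2O, rt) should then give the C9 allylic alcohol F2 as a mixture of C9 epimers, water attacking the allyl cation at C9, away from the quaternary, oxygen-bearing C12. Dess–Martin oxidation of F2 (CH2Cl2, rt) returns the route to 15.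

2. Step 15 (Wittig olefination of the lactol). The tertiary C12 hydroxyl may add in conjugate fashion to C6 of the new enone (closure to a bicyclic ether), or the hindered lactol may open too slowly for complete olefination. The fallback sets out from 18 and installs the C12 acetate before the aldehyde is released. LiAlH4 (THF, 0 °C) gives the C6,C12-diol F3. TESCl/imidazole (CH2Cl2, 0 °C) silylates only the primary hydroxyl to give the primary triethylsilyl ether F4. Ac2O/DMAP/Et3N acetylates the tertiary C12 hydroxyl to give the tertiary acetate F5. Swern oxidation (oxalyl chloride, DMSO, Et3N, −78 → −20 °C) converts the primary triethylsilyl ether directly, leaving the secondary tert-butyldimethylsilyl ether, and gives the C6 aldehyde F6. Wittig reaction with 22 (CH2Cl2, rt) gives the C12-acetoxy enone F7, which has no free hydroxyl. Reduction with (R)-2-methyl-CBS-oxazaborolidine and catecholborane gives the (4S)-allylic alcohol F8, and acetylation of its C4 hydroxyl (Ac2O, DMAP, Et3N) returns the route to 25.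

3. Step 4 (CBS reduction of enone 6). Enantiofacial discrimination may be insufficient, because the two flanks of the small cyclopentenone carbonyl differ only modestly in size, and the wrong enantiomer would then be carried through the Claisen transfer into the whole series. The fallback sets out from 6 and replaces catalyst control by enzymatic resolution. Luche reduction (NaBH4, CeCl3·7H2O, MeOH, 0 °C) gives the racemic allylic alcohol F9. Lipase-catalysed transesterification (Burkholderia cepacia lipase, vinyl acetate, hexane, rt) should acylate the (R)-enantiomer selectively to the (R)-acetate F10, which is separated from the unreacted enantiomer of F9. Methanolysis of F10 (K2CO3, MeOH, rt) returns the route to 7.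

Further compounds
F1 | step 9 | 4-bromo-6a-(oct-2-yn-1-yl)-3,3a,4,6a-tetrahydro-2H-cyclopenta[b]furan-2-one, ring fusion as in 14, C9 (ring C4) epimers | CCCCCC#CC[C@]12OC(=O)C[C@H]1C(Br)C=C2
F2 | step 9 | 4-hydroxy-6a-(oct-2-yn-1-yl)-3,3a,4,6a-tetrahydro-2H-cyclopenta[b]furan-2-one, ring fusion as in 14, C9 (ring C4) epimers | CCCCCC#CC[C@]12OC(=O)C[C@H]1C(O)C=C2
F3 | step 15 | 2-[(1S,2R,5S)-5-[(tert-butyldimethylsilyl)oxy]-2-hydroxy-2-[(2Z)-oct-2-en-1-yl]cyclopent-3-en-1-yl]ethan-1-ol | CCCCC/C=C\C[C@@]1(O)C=C[C@H](O[Si](C)(C)C(C)(C)C)[C@@H]1CCO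
F4 | step 15 | (1R,4S,5S)-4-[(tert-butyldimethylsilyl)oxy]-1-[(2Z)-oct-2-en-1-yl]-5-{2-[(triethylsilyl)oxy]ethyl}cyclopent-2-en-1-ol | CCCCC/C=C\C[C@@]1(O)C=C[C@H](O[Si](C)(C)C(C)(C)C)[C@@H]1CCO[Si](CC)(CC)CC
F5 | step 15 | (1R,4S,5S)-4-[(tert-butyldimethylsilyl)oxy]-1-[(2Z)-oct-2-en-1-yl]-5-{2-[(triethylsilyl)oxy]ethyl}cyclopent-2-en-1-yl acetate | CCCCC/C=C\C[C@@]1(OC(C)=O)C=C[C@H](O[Si](C)(C)C(C)(C)C)[C@@H]1CCO[Si](CC)(CC)CC
F6 | step 15 | 2-[(1S,2R,5S)-2-acetoxy-5-[(tert-butyldimethylsilyl)oxy]-2-[(2Z)-oct-2-en-1-yl]cyclopent-3-en-1-yl]acetaldehyde | CCCCC/C=C\C[C@@]1(OC(C)=O)C=C[C@H](O[Si](C)(C)C(C)(C)C)[C@@H]1CC=O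
F7 | step 15 | methyl (5E,8S,9S,12R,14Z)-12-acetoxy-9-[(tert-butyldimethylsilyl)oxy]-4-oxoprosta-5,10,14-trien-1-oate | CCCCC/C=C\C[C@@]1(OC(C)=O)C=C[C@H](O[Si](C)(C)C(C)(C)C)[C@@H]1C/C=C/C(=O)CCC(=O)OC
F8 | step 15 | methyl (4S,5E,8S,9S,12R,14Z)-12-acetoxy-9-[(tert-butyldimethylsilyl)oxy]-4-hydroxyprosta-5,10,14-trien-1-oate | CCCCC/C=C\C[C@@]1(OC(C)=O)C=C[C@H](O[Si](C)(C)C(C)(C)C)[C@@H]1C/C=C/[C@@H](O)CCC(=O)OC
F9 | step 4 | racemic 2-(oct-2-yn-1-yl)cyclopent-2-en-1-ol | CCCCCC#CCC1=CCCC1O
F10 | step 4 | (1R)-2-(oct-2-yn-1-yl)cyclopent-2-en-1-yl acetate | CC(=O)O[C@@H]1CCC=C1CC#CCCCCC
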